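**Plan**

- Retrosynthesis: the pyran ring is opened at O1–C2 to give a 1,3-diarylpropan-1-ol. Ring B is then cut at C1'–C2' and C5'–C6' into a four-carbon diene and a two-carbon alkyne. The ynone goes back through a Weinreb amide to dihydroumbelliferone.
- Enabling feature: C2'(prenyl)–C3'(OH)–C4'(OH)–C5'(prenyl) of ring B reads the same from either end. These four carbons therefore correspond to the bis(silyl enol ether) of a symmetrical 1,2-diketone with two homoprenyl arms. C1' and C6' are the two alkyne carbons of a terminal ynone whose carbonyl carbon is C2 of the flavan.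
- Forward order: the diene (2 steps) and the ring A ynone (7 steps) are made separately. Ring B is then built on the ring A side chain by [4+2] cycloaddition and dehydrogenation, and the pyran ring (ring C) is closed last.
- Stereochemistry: the only stereocentre, C2 (S), comes from asymmetric transfer hydrogenation of the C2 ketone to the (R)-carbinol, which is inverted in the Mitsunobu ring closure.

Key step: step 10

Remark: the SMILES is read as the (2S)-flavan. Dienone 12 and cycloadduct 17 are transient racemic species whose stereocentres disappear in the same step.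

**Route**

Step 1
Reactants: 1 5-bromo-2-methylpent-2-ene (2.3 equiv); 2 N,N'-dimethoxy-N,N'-dimethyloxamide
Product: 4 2,11-dimethyldodeca-2,10-diene-6,7-dione, via homoprenylmagnesium bromide 3 (not isolated)
Conditions: Mg, THF, 40 °C; then 2, THF, −78 → 0 °C; 1 M HCl, 0 °C
Reagents that add atoms: none
Why: Grignard formation followed by a twofold Weinreb ketone synthesis, in which each N-methoxy-N-methylamide carbonyl should accept exactly one homoprenyl group and stop at the ketone stage, so the symmetrical 1,2-diketone is released on acidic work-up.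

Step 2
Reactants: 4 2,11-dimethyldodeca-2,10-diene-6,7-dione
Product: 5 (5Z,7Z)-6,7-bis(tert-butyldimethylsilyloxy)-2,11-dimethyldodeca-2,5,7,10-tetraene
Conditions: TBSOTf (2.4 equiv), Et3N (3 equiv), CH2Cl2, 0 °C → rt; cold NaHCO3 work-up
Reagents that add atoms: tert-butyldimethylsilyl trifluoromethanesulfonate, CC(C)(C)[Si](C)(C)OS(=O)(=O)C(F)(F)F
Why: Soft enolisation and O-silylation of both carbonyls (silyl enol ether formation) under equilibrating amine/silyl triflate conditions should favour the (Z,Z)-diene, in which each prenyl-bearing CH2 arm lies anti to the bulky neighbouring enol carbon.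

Step 3
Reactants: 6 umbelliferone (7-hydroxy-2H-chromen-2-one)
Product: 7 7-hydroxychroman-2-one (dihydroumbelliferone)
Conditions: H2 (3 atm), 10% Pd/C, AcOH, 50 °C
Reagents that add atoms: none
Why: Heterogeneous catalytic hydrogenation should saturate only the conjugated C3=C4 bond of the pyranone and leave the benzene ring and the lactone intact.

Step 4
Reactants: 7 7-hydroxychroman-2-one; 8 prenyl bromide (1-bromo-3-methylbut-2-en-1-yl bromide, i.e. 1-bromo-3-methylbut-2-ene)
Product: 9 7-(3-methylbut-2-en-1-yloxy)chroman-2-one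
Conditions: K2CO3, dry acetone, rt → 50 °C
Reagents that add atoms: none
Why: Williamson ether synthesis, in which the phenoxide should displace the primary allylic bromide by SN2 while the anhydrous heterogeneous base leaves the aryl lactone closed.

Step 5
Reactants: 9 7-(3-methylbut-2-en-1-yloxy)chroman-2-one
Product: 10 3-[2-hydroxy-4-(3-methylbut-2-en-1-yloxy)phenyl]-N-methoxy-N-methylpropanamide
Conditions: MeNHOMe·HCl (2.5 equiv), iPrMgCl (5 equiv), THF, −20 → 0 °C; aq. NH4Cl
Reagents that add atoms: N,O-dimethylhydroxylamine hydrochloride, CNOC.Cl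
Why: Aminolysis of the activated aryl lactone by the magnesium amide made in the flask (Weinreb amide formation) should open the ring and free the phenol that later becomes O1.

Step 6
Reactants: 10 3-[2-hydroxy-4-(3-methylbut-2-en-1-yloxy)phenyl]-N-methoxy-N-methylpropanamide
Product: 11 N-methoxy-3-[2-(methoxymethoxy)-4-(3-methylbut-2-en-1-yloxy)phenyl]-N-methylpropanamide
Conditions: MOMCl, iPr2NEt, CH2Cl2, 0 °C → rt
Reagents that add atoms: chloromethyl methyl ether, COCCl
Why: O-Alkylation of the phenol gives a MOM acetal that should survive heat, Grignard reagents and DDQ and can later be removed without touching aryl silyl ethers.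

Step 7
Reactants: 11 N-methoxy-3-[2-(methoxymethoxy)-4-(3-methylbut-2-en-1-yloxy)phenyl]-N-methylpropanamide
Product: 13 3-[4-hydroxy-2-(methoxymethoxy)-5-(2-methylbut-3-en-2-yl)phenyl]-N-methoxy-N-methylpropanamide, via ortho-dienone 12 (not isolated)
Conditions: PhNEt2, 185 °C (sealed tube or microwave), argon, short reaction time
Reagents that add atoms: none
Why: Aromatic Claisen rearrangement, in which the [3,3] shift of the aryl prenyl ether should deliver the 1,1-dimethylallyl group to the free ortho carbon para to the MOM ether (favoured over the crowded carbon between the two oxygens, as in related 2-alkoxy-4-prenyloxyphenyl systems) before the dienone tautomerises to the phenol.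

Step 8
Reactants: 13 3-[4-hydroxy-2-(methoxymethoxy)-5-(2-methylbut-3-en-2-yl)phenyl]-N-methoxy-N-methylpropanamide
Product: 14 3-[4-(tert-butyldimethylsilyloxy)-2-(methoxymethoxy)-5-(2-methylbut-3-en-2-yl)phenyl]-N-methoxy-N-methylpropanamide
Conditions: TBSCl, imidazole, DMAP (cat.), DMF, 40 °C
Reagents that add atoms: tert-butyldimethylsilyl chloride, CC(C)(C)[Si](C)(C)Cl
Why: Imidazole-mediated silylation of the hindered phenol should work with gentle warming and avoids silyl triflate/pyridine-base conditions that could attack the MOM acetal.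

Step 9
Reactants: 14 3-[4-(tert-butyldimethylsilyloxy)-2-(methoxymethoxy)-5-(2-methylbut-3-en-2-yl)phenyl]-N-methoxy-N-methylpropanamide; 15 ethynylmagnesium bromide
Product: 16 5-[4-(tert-butyldimethylsilyloxy)-2-(methoxymethoxy)-5-(2-methylbut-3-en-2-yl)phenyl]pent-1-yn-3-one (ring A ethynyl ketone)
Conditions: 15 (3 equiv), THF, 0 °C → rt; inverse quench into cold 1 M HCl
Reagents that add atoms: none
Why: Weinreb ketone synthesis should stop at the ynone without over-addition, and the cold acidic inverse quench protonates the liberated N,O-dimethylhydroxylamine before it can add to the ynone.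

Step 10
Reactants: 5 (5Z,7Z)-6,7-bis(tert-butyldimethylsilyloxy)-2,11-dimethyldodeca-2,5,7,10-tetraene (1.3 equiv); 16 ring A ethynyl ketone
Product: 18 1-[3,4-bis(tert-butyldimethylsilyloxy)-2,5-bis(3-methylbut-2-en-1-yl)phenyl]-3-[4-(tert-butyldimethylsilyloxy)-2-(methoxymethoxy)-5-(2-methylbut-3-en-2-yl)phenyl]propan-1-one (protected dihydrochalcone), via cis-cyclohexa-1,4-diene cycloadduct 17 (not isolated)
Conditions: BHT (cat.), PhMe, 110 °C, sealed tube; then DDQ (1.3 equiv), PhMe, 0 °C → rt
Reagents that add atoms: none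
Why: The electron-rich 2,3-bis(silyloxy)diene 5 and the electron-poor terminal ynone 16 should combine in a concerted, suprafacial, normal-electron-demand [4+2] cycloaddition that forms C1'–C2' and C5'–C6' together, after which DDQ removes the two doubly allylic ring hydrogens (hydride abstraction next to the silyl enol ether, then proton loss) to give the arene. The closest known reaction type is the Diels–Alder reaction of 2,3-bis(trialkylsilyloxy)buta-1,3-dienes with acetylenic ketones or esters followed by dehydrogenation to catechol bis(silyl ethers). The six-membered carbocycle (ring B) closes by intermolecular [4+2] cycloaddition, both new sigma bonds forming in the same event, so no separate ring-closing step arises. The two sp3 carbons of 17 are cis because both arms sit on the outside of the (Z,Z)-diene, but both centres are erased on aromatisation, so no stereocontrol is needed. No regiocontrol is needed because the diene is symmetrical end to end; chemoselectivity for the ynone is secured because none of the three isolated C=C bonds is conjugated to an acceptor; and selective dehydrogenation is secured because only the ring C–H bonds of 17 are both doubly allylic and adjacent to an enol ether, so DDQ at 0 °C should be consumed there before any benzylic position reacts. The (Z,Z) geometry keeps the s-cis conformer reachable and excludes a 1,5-hydrogen shift, and any (E)-configured diene isomer should simply remain unreacted.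

Step 11
Reactants: 18 protected dihydrochalcone
Product: 20 1-[3,4-bis(tert-butyldimethylsilyloxy)-2,5-bis(3-methylbut-2-en-1-yl)phenyl]-3-[4-(tert-butyldimethylsilyloxy)-2-hydroxy-5-(2-methylbut-3-en-2-yl)phenyl]propan-1-one, via aryl trimethylsilyl ether 19 (not isolated)
Conditions: TMSOTf (2 equiv), 2,2'-bipyridyl (3 equiv), MeCN, 0 °C → rt; then H2O, rt
Reagents that add atoms: none
Why: Silyl triflate/2,2'-bipyridyl cleavage of an aromatic MOM ether converts the acetal under buffered, non-protic conditions into the labile aryl trimethylsilyl ether, which water hydrolyses, so the three aryl TBS ethers and the alkenes should be spared and the ketone is never exposed to the protic acid that would ketalise it with the new phenol.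

Step 12
Reactants: 20 keto-phenol
Product: 21 (1R)-1-[3,4-bis(tert-butyldimethylsilyloxy)-2,5-bis(3-methylbut-2-en-1-yl)phenyl]-3-[4-(tert-butyldimethylsilyloxy)-2-hydroxy-5-(2-methylbut-3-en-2-yl)phenyl]propan-1-ol
Conditions: RuCl(p-cymene)[(R,R)-TsDPEN] (3 mol %), HCO2H/Et3N (5:2), EtOAc, 40 °C
Reagents that add atoms: none
Why: Noyori–Ikariya asymmetric transfer hydrogenation, in which the (R,R)-TsDPEN ruthenium hydride should deliver hydrogen to the ketone face fixed by the CH/π contact between the cymene ligand and ring B (the sense that gives (R)-1-arylalkanols from aryl alkyl ketones) without reducing the isolated alkenes.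

Step 13
Reactants: 21 (R)-carbinol
Product: 22 (2S)-2-[3,4-bis(tert-butyldimethylsilyloxy)-2,5-bis(3-methylbut-2-en-1-yl)phenyl]-7-(tert-butyldimethylsilyloxy)-6-(2-methylbut-3-en-2-yl)chromane
Conditions: PPh3, DIAD, PhMe, 0 °C
Reagents that add atoms: none
Why: Mitsunobu etherification, in which the carbinol oxygen activated by PPh3/DIAD is displaced intramolecularly by the ring A phenol oxygen (SN2, 6-exo-tet), so O1–C2 should form with inversion and C2 becomes (S), with the non-polar solvent and low temperature chosen to suppress ionisation of the electron-rich benzylic centre.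

Step 14
Reactants: 22 tris-silylated (2S)-flavan
Product: 23 4-[(2S)-7-hydroxy-6-(2-methylbut-3-en-2-yl)-3,4-dihydro-2H-chromen-2-yl]-3,6-bis(3-methylbut-2-en-1-yl)benzene-1,2-diol (target)
Conditions: Bu4NF (3.5 equiv), AcOH (3.5 equiv), THF, 0 °C → rt, argon
Reagents that add atoms: none
Why: Fluoride-induced Si–O cleavage should remove all three aryl silyl ethers, while the acetic acid buffer keeps the liberated 4'-phenoxide from opening the pyran ring through a para-quinone methide (which would scramble C2) and exclusion of air protects the catechol.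

**Compound list**

1 | 5-bromo-2-methylpent-2-ene | CC(C)=CCCBr | starting material
2 | N,N'-dimethoxy-N,N'-dimethyloxamide | CON(C)C(=O)C(=O)N(C)OC | starting material
3 | (4-methylpent-3-en-1-yl)magnesium bromide (homoprenylmagnesium bromide) | CC(C)=CCC[Mg]Br | intermediate
4 | 2,11-dimethyldodeca-2,10-diene-6,7-dione | CC(C)=CCCC(=O)C(=O)CCC=C(C)C | intermediate
5 | (5Z,7Z)-6,7-bis(tert-butyldimethylsilyloxy)-2,11-dimethyldodeca-2,5,7,10-tetraene | CC(C)=CC/C=C(O[Si](C)(C)C(C)(C)C)/C(O[Si](C)(C)C(C)(C)C)=C/CC=C(C)C | intermediate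
6 | umbelliferone (7-hydroxy-2H-chromen-2-one) | O=c1ccc2ccc(O)cc2o1 | starting material
7 | 7-hydroxychroman-2-one | O=C1CCc2ccc(O)cc2O1 | intermediate
8 | prenyl bromide (1-bromo-3-methylbut-2-ene) | CC(C)=CCBr | starting material
9 | 7-(3-methylbut-2-en-1-yloxy)chroman-2-one | O=C1CCc2ccc(OCC=C(C)C)cc2O1 | intermediate
10 | 3-[2-hydroxy-4-(3-methylbut-2-en-1-yloxy)phenyl]-N-methoxy-N-methylpropanamide | CON(C)C(=O)CCc1ccc(OCC=C(C)C)cc1O | intermediate
11 | N-methoxy-3-[2-(methoxymethoxy)-4-(3-methylbut-2-en-1-yloxy)phenyl]-N-methylpropanamide | CON(C)C(=O)CCc1ccc(OCC=C(C)C)cc1OCOC | intermediate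
12 | N-methoxy-3-[6-(methoxymethoxy)-3-(2-methylbut-3-en-2-yl)-4-oxocyclohexa-1,5-dien-1-yl]-N-methylpropanamide (ortho-dienone, racemic) | CON(C)C(=O)CCC1=CC(C(C)(C)C=C)C(=O)C=C1OCOC | intermediate
13 | 3-[4-hydroxy-2-(methoxymethoxy)-5-(2-methylbut-3-en-2-yl)phenyl]-N-methoxy-N-methylpropanamide | CON(C)C(=O)CCc1cc(C(C)(C)C=C)c(O)cc1OCOC | intermediate
14 | 3-[4-(tert-butyldimethylsilyloxy)-2-(methoxymethoxy)-5-(2-methylbut-3-en-2-yl)phenyl]-N-methoxy-N-methylpropanamide | CON(C)C(=O)CCc1cc(C(C)(C)C=C)c(O[Si](C)(C)C(C)(C)C)cc1OCOC | intermediate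
15 | ethynylmagnesium bromide | C#C[Mg]Br | starting material
16 | 5-[4-(tert-butyldimethylsilyloxy)-2-(methoxymethoxy)-5-(2-methylbut-3-en-2-yl)phenyl]pent-1-yn-3-one | C#CC(=O)CCc1cc(C(C)(C)C=C)c(O[Si](C)(C)C(C)(C)C)cc1OCOC | intermediate
17 | 1-[cis-4,5-bis(tert-butyldimethylsilyloxy)-3,6-bis(3-methylbut-2-en-1-yl)cyclohexa-1,4-dien-1-yl]-3-[4-(tert-butyldimethylsilyloxy)-2-(methoxymethoxy)-5-(2-methylbut-3-en-2-yl)phenyl]propan-1-one (racemic, relative configuration shown) | C=CC(C)(C)c1cc(CCC(=O)C2=C[C@@H](CC=C(C)C)C(O[Si](C)(C)C(C)(C)C)=C(O[Si](C)(C)C(C)(C)C)[C@H]2CC=C(C)C)c(OCOC)cc1O[Si](C)(C)C(C)(C)C | intermediate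
18 | 1-[3,4-bis(tert-butyldimethylsilyloxy)-2,5-bis(3-methylbut-2-en-1-yl)phenyl]-3-[4-(tert-butyldimethylsilyloxy)-2-(methoxymethoxy)-5-(2-methylbut-3-en-2-yl)phenyl]propan-1-one | C=CC(C)(C)c1cc(CCC(=O)c2cc(CC=C(C)C)c(O[Si](C)(C)C(C)(C)C)c(O[Si](C)(C)C(C)(C)C)c2CC=C(C)C)c(OCOC)cc1O[Si](C)(C)C(C)(C)C | intermediate
19 | 1-[3,4-bis(tert-butyldimethylsilyloxy)-2,5-bis(3-methylbut-2-en-1-yl)phenyl]-3-[4-(tert-butyldimethylsilyloxy)-5-(2-methylbut-3-en-2-yl)-2-(trimethylsilyloxy)phenyl]propan-1-one | C=CC(C)(C)c1cc(CCC(=O)c2cc(CC=C(C)C)c(O[Si](C)(C)C(C)(C)C)c(O[Si](C)(C)C(C)(C)C)c2CC=C(C)C)c(O[Si](C)(C)C)cc1O[Si](C)(C)C(C)(C)C | intermediate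
20 | 1-[3,4-bis(tert-butyldimethylsilyloxy)-2,5-bis(3-methylbut-2-en-1-yl)phenyl]-3-[4-(tert-butyldimethylsilyloxy)-2-hydroxy-5-(2-methylbut-3-en-2-yl)phenyl]propan-1-one | C=CC(C)(C)c1cc(CCC(=O)c2cc(CC=C(C)C)c(O[Si](C)(C)C(C)(C)C)c(O[Si](C)(C)C(C)(C)C)c2CC=C(C)C)c(O)cc1O[Si](C)(C)C(C)(C)C | intermediate
21 | (1R)-1-[3,4-bis(tert-butyldimethylsilyloxy)-2,5-bis(3-methylbut-2-en-1-yl)phenyl]-3-[4-(tert-butyldimethylsilyloxy)-2-hydroxy-5-(2-methylbut-3-en-2-yl)phenyl]propan-1-ol | C=CC(C)(C)c1cc(CC[C@@H](O)c2cc(CC=C(C)C)c(O[Si](C)(C)C(C)(C)C)c(O[Si](C)(C)C(C)(C)C)c2CC=C(C)C)c(O)cc1O[Si](C)(C)C(C)(C)C | intermediate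
22 | (2S)-2-[3,4-bis(tert-butyldimethylsilyloxy)-2,5-bis(3-methylbut-2-en-1-yl)phenyl]-7-(tert-butyldimethylsilyloxy)-6-(2-methylbut-3-en-2-yl)chromane | C=CC(C)(C)c1cc2c(cc1O[Si](C)(C)C(C)(C)C)O[C@H](c1cc(CC=C(C)C)c(O[Si](C)(C)C(C)(C)C)c(O[Si](C)(C)C(C)(C)C)c1CC=C(C)C)CC2 | intermediate
23 | 4-[(2S)-7-hydroxy-6-(2-methylbut-3-en-2-yl)-3,4-dihydro-2H-chromen-2-yl]-3,6-bis(3-methylbut-2-en-1-yl)benzene-1,2-diol | C=CC(C)(C)c1cc2c(cc1O)O[C@H](c1cc(CC=C(C)C)c(O)c(O)c1CC=C(C)C)CC2 | target

**Step count**

Total: 14 steps. Longest linear sequence: 12 steps (umbelliferone 6 → 23, steps 3–14); the diene branch contributes steps 1–2.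

**Steps most likely to fail**

1. Step 10 (cycloaddition/dehydrogenation). The two bulky silyloxy groups may resist the planar s-cis arrangement of the 1,4-disubstituted diene. The cycloaddition could then be slower than thermal oligomerisation of the terminal ynone, or the oxidation could run on past the arene at the prenyl methylene groups.
   Fallback: the diene would be rebuilt with smaller silyl groups, setting out from diketone 4 with ynone 16 unchanged. TMSOTf/Et3N in CH2Cl2 should give (5Z,7Z)-2,11-dimethyl-6,7-bis(trimethylsilyloxy)dodeca-2,5,7,10-tetraene F1, the classical, less hindered diene type. Heating F1 with 16 in toluene at 80–100 °C should give the cis-cyclohexa-1,4-diene bis(trimethylsilyl enol ether) F2, which is not isolated. Exactly one equivalent of DDQ at 0 °C should aromatise it to the bis(trimethylsilyl) catechol ether F3. Brief methanolysis (MeOH, trace citric acid, 0 °C) should release the catechol ketone F4. TBSCl/imidazole in DMF would then silylate both hydroxyls and return to the route at dihydrochalcone 18.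

2. Step 7 (aromatic Claisen rearrangement). The allyl unit may migrate to the carbon between the two oxygens. The first-formed ortho-(1,1-dimethylallyl)phenol may also react on at 185 °C by abnormal Claisen isomerisation, cyclisation of the phenol onto the new vinyl group, or loss of the prenyl group.
   Fallback: the quaternary aryl–carbon bond would be made by cross-coupling instead of a sigmatropic shift, setting out from 7-hydroxychroman-2-one 7. TBSCl/imidazole should give 7-(tert-butyldimethylsilyloxy)chroman-2-one F5. MeNHOMe·HCl/iPrMgCl should open it to 3-[4-(tert-butyldimethylsilyloxy)-2-hydroxyphenyl]-N-methoxy-N-methylpropanamide F6. MOMCl/iPr2NEt should give the MOM ether F7. NBS in MeCN at 0 °C should brominate para to the MOM ether and ortho to the silyl ether, giving the aryl bromide F8. A ligand-controlled, γ-selective Suzuki–Miyaura coupling of F8 with prenylboronic acid pinacol ester (Pd(OAc)2, bulky biarylphosphine, K3PO4, aqueous THF, 40 °C) should attach the allyl unit through its tertiary carbon and return to the route at amide 14.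

3. Step 12 (asymmetric transfer hydrogenation). The ortho prenyl group twists ring B out of conjugation with the carbonyl. Hydride transfer from the ruthenium catalyst, which relies on an aryl CH/π contact, may therefore be slow and poorly face-selective, leaving ketone or giving carbinol of low enantiomeric purity.
   Fallback: the ketone would be reduced under steric control by a Corey–Bakshi–Shibata reduction, setting out from keto-phenol 20. (S)-2-Methyl-CBS-oxazaborolidine with catecholborane in toluene at −78 °C distinguishes the large aryl group from the CH2 chain, tolerates ortho substitution and does not hydroborate the isolated alkenes at this temperature. It should give the same (R)-carbinol and return to the route at 21; no new compound arises (F0).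

**Further compounds**

F1 | step 10 | (5Z,7Z)-2,11-dimethyl-6,7-bis(trimethylsilyloxy)dodeca-2,5,7,10-tetraene | CC(C)=CC/C=C(O[Si](C)(C)C)/C(O[Si](C)(C)C)=C/CC=C(C)C
F2 | step 10 | 1-[cis-3,6-bis(3-methylbut-2-en-1-yl)-4,5-bis(trimethylsilyloxy)cyclohexa-1,4-dien-1-yl]-3-[4-(tert-butyldimethylsilyloxy)-2-(methoxymethoxy)-5-(2-methylbut-3-en-2-yl)phenyl]propan-1-one (racemic, not isolated) | C=CC(C)(C)c1cc(CCC(=O)C2=C[C@@H](CC=C(C)C)C(O[Si](C)(C)C)=C(O[Si](C)(C)C)[C@H]2CC=C(C)C)c(OCOC)cc1O[Si](C)(C)C(C)(C)C
F3 | step 10 | 1-[2,5-bis(3-methylbut-2-en-1-yl)-3,4-bis(trimethylsilyloxy)phenyl]-3-[4-(tert-butyldimethylsilyloxy)-2-(methoxymethoxy)-5-(2-methylbut-3-en-2-yl)phenyl]propan-1-one | C=CC(C)(C)c1cc(CCC(=O)c2cc(CC=C(C)C)c(O[Si](C)(C)C)c(O[Si](C)(C)C)c2CC=C(C)C)c(OCOC)cc1O[Si](C)(C)C(C)(C)C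
F4 | step 10 | 1-[3,4-dihydroxy-2,5-bis(3-methylbut-2-en-1-yl)phenyl]-3-[4-(tert-butyldimethylsilyloxy)-2-(methoxymethoxy)-5-(2-methylbut-3-en-2-yl)phenyl]propan-1-one | C=CC(C)(C)c1cc(CCC(=O)c2cc(CC=C(C)C)c(O)c(O)c2CC=C(C)C)c(OCOC)cc1O[Si](C)(C)C(C)(C)C
F5 | step 7 | 7-(tert-butyldimethylsilyloxy)chroman-2-one | O=C1CCc2ccc(O[Si](C)(C)C(C)(C)C)cc2O1
F6 | step 7 | 3-[4-(tert-butyldimethylsilyloxy)-2-hydroxyphenyl]-N-methoxy-N-methylpropanamide | CON(C)C(=O)CCc1ccc(O[Si](C)(C)C(C)(C)C)cc1O
F7 | step 7 | 3-[4-(tert-butyldimethylsilyloxy)-2-(methoxymethoxy)phenyl]-N-methoxy-N-methylpropanamide | CON(C)C(=O)CCc1ccc(O[Si](C)(C)C(C)(C)C)cc1OCOC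
F8 | step 7 | 3-[5-bromo-4-(tert-butyldimethylsilyloxy)-2-(methoxymethoxy)phenyl]-N-methoxy-N-methylpropanamide | CON(C)C(=O)CCc1cc(Br)c(O[Si](C)(C)C(C)(C)C)cc1OCOC
F0 | step 12 | none | none
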